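**Plan**

1. Numbering: the upper flavan (U) and the lower flavan (L) carry ordinary flavan numbers. Retrosynthesis cuts first the 14 O-benzyl groups and a blocking bromine at C8(L); then both aryl bonds of C4(U), namely C4(U)–C4a(U) (ring C of U) and C4(U)–C6(L), which turns C4(U) into an aldehyde carbon; then the aryl ether O1(U)–C8a(U) and the C2(U)–C3(U) bond (aldol); in the lower half, the gallate ester.
2. Forward: an aldol joins ring B(U) to the C2–C3–C4 chain, an O-arylation hangs ring A(U) on O1, and the key step closes ring C(U) at C4–C4a and, in the same flask, bonds C4(U) to C6(L) of the finished lower unit. The lower unit comes from natural (−)-epigallocatechin by benzylation, galloylation and C8 bromination. Hydrogenolysis ends the route.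
3. Enabling feature: ring A(U) is a phloroglucinol ring, so C4a(U) is ortho to O1 and ortho/para to O5 and O7, and the path C4a–C8a–O1–C2–C3–C4 makes a six-membered closure. C4(U) is benzylic to two such trioxygenated rings, so one aldehyde carbon can take up both arenes in turn. C8(L) is capped, so only C6(L) can answer.
4. Stereochemistry: C2(U) and C3(U) come from one auxiliary-controlled syn-glycolate aldol; the ether is made at oxygen, so C2(U) is kept; C4(U) arises by substrate control (attack anti to the C3 benzyloxy group) in the key step; C2(L) and C3(L) are bought with (−)-epigallocatechin.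

Key step: step 10

Remark: flavan-4-ol 15 is expected as a mixture of C4 epimers; this does not matter because C4 is ionised again in the same flask, so its SMILES carries no C4 descriptor.

**Route**

Step 1
Reactants: 1 3,4,5-tris(benzyloxy)benzaldehyde; 2 (S)-4-benzyl-3-[2-(benzyloxy)acetyl]oxazolidin-2-one
Product: 3 (S)-4-benzyl-3-[(2S,3R)-2-(benzyloxy)-3-hydroxy-3-[3,4,5-tris(benzyloxy)phenyl]propanoyl]oxazolidin-2-one
Conditions: 2, Bu2BOTf, Et3N, CH2Cl2, −78 → 0 °C; then 1, −78 → 0 °C; pH 7 buffer, MeOH, H2O2, 0 °C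
Reagents that add atoms: none
Why: Evans syn-glycolate aldol, in which the Z-boron enolate of 2 should react through a closed chair transition state on the face away from the auxiliary benzyl group, setting both new stereocentres together as the (2S,3R) syn adduct (the future C3 and C2 of the upper flavan, with the C3 oxygen already benzylated).

Step 2
Reactants: 3 the aldol adduct
Product: 4 (1R,2R)-2-(benzyloxy)-1-[3,4,5-tris(benzyloxy)phenyl]propane-1,3-diol
Conditions: LiBH4, H2O (1 equiv), THF, 0 °C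
Reagents that add atoms: none
Why: Reductive removal of the oxazolidinone auxiliary by borohydride reduction of the imide carbonyl, a standard operation on Evans aldol adducts that touches neither stereocentre and frees the auxiliary for recovery.

Step 3
Reactants: 4 the diol
Product: 5 (1R,2R)-2-(benzyloxy)-3-[(triisopropylsilyl)oxy]-1-[3,4,5-tris(benzyloxy)phenyl]propan-1-ol
Conditions: TIPSCl, imidazole, DMF, 0 °C → rt
Reagents that add atoms: triisopropylsilyl chloride, CC(C)[Si](Cl)(C(C)C)C(C)C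
Why: Selective silylation of the primary hydroxyl, in which the bulky triisopropylsilyl group should discriminate against the hindered benzylic hydroxyl and, unlike smaller silyl groups, should not migrate to it under the basic conditions of the next step.

Step 4
Reactants: 5 the secondary benzylic alcohol; 6 1-bromo-3,5-bis(benzyloxy)benzene
Product: 7 [(2R,3R)-2-(benzyloxy)-3-[3,5-bis(benzyloxy)phenoxy]-3-[3,4,5-tris(benzyloxy)phenyl]propoxy]triisopropylsilane
Conditions: [Pd(C3H5)Cl]2 (2 mol%), RockPhos (6 mol%), Cs2CO3, toluene, 90 °C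
Reagents that add atoms: none
Why: Palladium-catalysed C–O cross-coupling (Buchwald–Hartwig etherification) of a secondary alcohol with an aryl bromide whose meta alkoxy groups do not slow oxidative addition, the bulky biaryl phosphine favouring C–O reductive elimination over β-hydride elimination; because the bond is made at oxygen, the benzylic stereocentre is retained, as the 2,3-cis series requires.

Step 5
Reactants: 7 the silyl ether
Product: 8 (2R,3R)-2-(benzyloxy)-3-[3,5-bis(benzyloxy)phenoxy]-3-[3,4,5-tris(benzyloxy)phenyl]propan-1-ol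
Conditions: TBAF, THF, 0 °C → rt
Reagents that add atoms: none
Why: Fluoride-induced desilylation, which should leave the benzyl ethers and the benzylic aryl ether untouched.

Step 6
Reactants: 8 the primary alcohol
Product: 9 (2S,3R)-2-(benzyloxy)-3-[3,5-bis(benzyloxy)phenoxy]-3-[3,4,5-tris(benzyloxy)phenyl]propanal
Conditions: Dess–Martin periodinane, CH2Cl2, 0 °C → rt; used crude
Reagents that add atoms: none
Why: Dess–Martin oxidation under base-free conditions, chosen so that the α-benzyloxy aldehyde should neither epimerise nor lose the β-aryloxy group by elimination (the change of descriptor at C2 is only a change of priorities).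

Step 7
Reactants: 10 (−)-epigallocatechin
Product: 11 (2R,3R)-5,7-bis(benzyloxy)-2-[3,4,5-tris(benzyloxy)phenyl]chroman-3-ol
Conditions: BnBr, K2CO3, DMF, 0 °C → rt, argon
Reagents that add atoms: benzyl bromide, BrCc1ccccc1
Why: Williamson etherification, in which carbonate deprotonates only the five phenols and leaves the C3 alcohol free, the mild base at room temperature under argon being chosen to avoid C2 epimerisation and oxidation of the pyrogallol ring.

Step 8
Reactants: 11 penta-O-benzyl-epigallocatechin; 12 3,4,5-tris(benzyloxy)benzoic acid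
Product: 13 (2R,3R)-5,7-bis(benzyloxy)-2-[3,4,5-tris(benzyloxy)phenyl]chroman-3-yl 3,4,5-tris(benzyloxy)benzoate
Conditions: DCC, DMAP, CH2Cl2, rt
Reagents that add atoms: none
Why: Steglich esterification of the C3 hydroxyl with benzyl-protected gallic acid, a standard way to galloylated benzyl-protected flavan-3-ols that touches no stereocentre.

Step 9
Reactants: 13 octa-O-benzyl-epigallocatechin gallate
Product: 14 (2R,3R)-5,7-bis(benzyloxy)-8-bromo-2-[3,4,5-tris(benzyloxy)phenyl]chroman-3-yl 3,4,5-tris(benzyloxy)benzoate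
Conditions: NBS, CH2Cl2, −78 → 0 °C
Reagents that add atoms: N-bromosuccinimide, O=C1CCC(=O)N1Br
Why: Electrophilic aromatic bromination, which in 5,7-di-O-benzyl flavan-3-ol derivatives should go to C8 of ring A in preference to C6 and to the less activated B and galloyl rings, so that bromine caps C8 and leaves C6 as the only free position of ring A.

Step 10
Reactants: 9 the aldehyde; 14 the 8-bromo lower unit (3 equiv, excess recovered)
Product: 16 (2R,3R)-5,7-bis(benzyloxy)-8-bromo-6-[(2R,3R,4R)-3,5,7-tris(benzyloxy)-2-[3,4,5-tris(benzyloxy)phenyl]chroman-4-yl]-2-[3,4,5-tris(benzyloxy)phenyl]chroman-3-yl 3,4,5-tris(benzyloxy)benzoate, via flavan-4-ol 15 (not isolated)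
Conditions: BF3·OEt2 (30 mol%), 4 Å MS, CH2Cl2, −78 → −30 °C
Reagents that add atoms: none
Why: Proposed new method: BF3 activates the aldehyde of 9, whose carbonyl carbon is attacked by the carbon of the 3,5-bis(benzyloxy)phenoxy ring that lies ortho to the ether oxygen and ortho/para to the two benzyloxy groups (intramolecular Friedel–Crafts hydroxyalkylation), closing ring C(U) through the C4–C4a bond in a 6-exo-trig mode to give flavan-4-ol 15; the acid then ionises C4–OH of 15 to the 5,7-dialkoxy-stabilised benzylic cation, which is captured by C6 of 14 in an intermolecular Friedel–Crafts alkylation, the one equivalent of water released being taken up by the sieves. The closest known reaction types are the acid-mediated twofold arylation of aldehydes to triarylmethanes (Baeyer condensation) and the Lewis acid-mediated C4 arylation of 4-oxygenated flavan-3-ols used for interflavan bonds; their tandem use on an acyclic 2-alkoxy-3-aryloxy aldehyde is the untested part. C2 and C3 enter unchanged from 9, the configuration at C4 of 15 is erased on ionisation, and the final C4 centre is set by substrate control: the arene should add to the half-chair cation on the face anti to the pseudoaxial C3 benzyloxy group and the C2 aryl group, giving the 3,4-trans (4β) product as in known couplings of 2,3-cis flavan C4 cations (the 4R descriptor of 16 denotes the same geometry as 4S in the target, since only the priorities differ). The ring closure has a single outcome because the two ortho positions of the symmetric dibenzyloxyphenoxy ring are equivalent, a five-membered closure by the less nucleophilic ring B is disfavoured, and an attack of 14 on the aldehyde ahead of cyclisation would converge on the same constitution. Regiochemistry in the lower unit is secured by the bromine at C8 of 14, and the excess of 14 should suppress further arylation of 16 at the free C6 and C8 positions of its upper ring A.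

Step 11
Reactants: 16 the protected dimer
Product: 17 epigallocatechin-(4β→6)-epigallocatechin 3-O-gallate, gallate on the lower unit (the target)
Conditions: H2 (1 atm), Pd(OH)2/C, THF/MeOH/H2O, rt
Reagents that add atoms: none
Why: Hydrogenolysis over Pd(OH)2/C should cleave the fourteen benzyl ethers and reduce the aryl C–Br bond in one operation, while the gallate ester, the pyran benzylic C–O bonds and all five stereocentres stay intact.

**Compound list**

1 | 3,4,5-tris(benzyloxy)benzaldehyde | O=Cc1cc(OCc2ccccc2)c(OCc2ccccc2)c(OCc2ccccc2)c1 | starting material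
2 | (S)-4-benzyl-3-[2-(benzyloxy)acetyl]oxazolidin-2-one | O=C(COCc1ccccc1)N1[C@@H](Cc2ccccc2)COC1=O | starting material
3 | (S)-4-benzyl-3-[(2S,3R)-2-(benzyloxy)-3-hydroxy-3-[3,4,5-tris(benzyloxy)phenyl]propanoyl]oxazolidin-2-one | O=C(N1[C@@H](Cc2ccccc2)COC1=O)[C@@H](OCc1ccccc1)[C@H](O)c1cc(OCc2ccccc2)c(OCc2ccccc2)c(OCc2ccccc2)c1 | intermediate
4 | (1R,2R)-2-(benzyloxy)-1-[3,4,5-tris(benzyloxy)phenyl]propane-1,3-diol | OC[C@@H](OCc1ccccc1)[C@H](O)c1cc(OCc2ccccc2)c(OCc2ccccc2)c(OCc2ccccc2)c1 | intermediate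
5 | (1R,2R)-2-(benzyloxy)-3-[(triisopropylsilyl)oxy]-1-[3,4,5-tris(benzyloxy)phenyl]propan-1-ol | CC(C)[Si](OC[C@@H](OCc1ccccc1)[C@H](O)c1cc(OCc2ccccc2)c(OCc2ccccc2)c(OCc2ccccc2)c1)(C(C)C)C(C)C | intermediate
6 | 1-bromo-3,5-bis(benzyloxy)benzene | Brc1cc(OCc2ccccc2)cc(OCc2ccccc2)c1 | starting material
7 | [(2R,3R)-2-(benzyloxy)-3-[3,5-bis(benzyloxy)phenoxy]-3-[3,4,5-tris(benzyloxy)phenyl]propoxy]triisopropylsilane | CC(C)[Si](OC[C@@H](OCc1ccccc1)[C@H](Oc1cc(OCc2ccccc2)cc(OCc2ccccc2)c1)c1cc(OCc2ccccc2)c(OCc2ccccc2)c(OCc2ccccc2)c1)(C(C)C)C(C)C | intermediate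
8 | (2R,3R)-2-(benzyloxy)-3-[3,5-bis(benzyloxy)phenoxy]-3-[3,4,5-tris(benzyloxy)phenyl]propan-1-ol | OC[C@@H](OCc1ccccc1)[C@H](Oc1cc(OCc2ccccc2)cc(OCc2ccccc2)c1)c1cc(OCc2ccccc2)c(OCc2ccccc2)c(OCc2ccccc2)c1 | intermediate
9 | (2S,3R)-2-(benzyloxy)-3-[3,5-bis(benzyloxy)phenoxy]-3-[3,4,5-tris(benzyloxy)phenyl]propanal | O=C[C@@H](OCc1ccccc1)[C@H](Oc1cc(OCc2ccccc2)cc(OCc2ccccc2)c1)c1cc(OCc2ccccc2)c(OCc2ccccc2)c(OCc2ccccc2)c1 | intermediate
10 | (−)-epigallocatechin, (2R,3R)-2-(3,4,5-trihydroxyphenyl)chromane-3,5,7-triol | O[C@@H]1Cc2c(cc(O)cc2O)O[C@@H]1c1cc(O)c(O)c(O)c1 | starting material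
11 | (2R,3R)-5,7-bis(benzyloxy)-2-[3,4,5-tris(benzyloxy)phenyl]chroman-3-ol | O[C@@H]1Cc2c(cc(OCc3ccccc3)cc2OCc2ccccc2)O[C@@H]1c1cc(OCc2ccccc2)c(OCc2ccccc2)c(OCc2ccccc2)c1 | intermediate
12 | 3,4,5-tris(benzyloxy)benzoic acid | OC(=O)c1cc(OCc2ccccc2)c(OCc2ccccc2)c(OCc2ccccc2)c1 | starting material
13 | (2R,3R)-5,7-bis(benzyloxy)-2-[3,4,5-tris(benzyloxy)phenyl]chroman-3-yl 3,4,5-tris(benzyloxy)benzoate | O=C(O[C@@H]1Cc2c(cc(OCc3ccccc3)cc2OCc2ccccc2)O[C@@H]1c1cc(OCc2ccccc2)c(OCc2ccccc2)c(OCc2ccccc2)c1)c1cc(OCc2ccccc2)c(OCc2ccccc2)c(OCc2ccccc2)c1 | intermediate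
14 | (2R,3R)-5,7-bis(benzyloxy)-8-bromo-2-[3,4,5-tris(benzyloxy)phenyl]chroman-3-yl 3,4,5-tris(benzyloxy)benzoate | O=C(O[C@@H]1Cc2c(c(Br)c(OCc3ccccc3)cc2OCc2ccccc2)O[C@@H]1c1cc(OCc2ccccc2)c(OCc2ccccc2)c(OCc2ccccc2)c1)c1cc(OCc2ccccc2)c(OCc2ccccc2)c(OCc2ccccc2)c1 | intermediate
15 | (2R,3R)-3,5,7-tris(benzyloxy)-2-[3,4,5-tris(benzyloxy)phenyl]chroman-4-ol (C4 epimers; formed in the flask, not isolated) | OC1c2c(OCc3ccccc3)cc(OCc3ccccc3)cc2O[C@H](c2cc(OCc3ccccc3)c(OCc3ccccc3)c(OCc3ccccc3)c2)[C@@H]1OCc1ccccc1 | intermediate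
16 | (2R,3R)-5,7-bis(benzyloxy)-8-bromo-6-[(2R,3R,4R)-3,5,7-tris(benzyloxy)-2-[3,4,5-tris(benzyloxy)phenyl]chroman-4-yl]-2-[3,4,5-tris(benzyloxy)phenyl]chroman-3-yl 3,4,5-tris(benzyloxy)benzoate | O=C(O[C@@H]1Cc2c(c(Br)c(OCc5ccccc5)c([C@H]3c4c(OCc5ccccc5)cc(OCc5ccccc5)cc4O[C@H](c4cc(OCc5ccccc5)c(OCc5ccccc5)c(OCc5ccccc5)c4)[C@@H]3OCc3ccccc3)c2OCc2ccccc2)O[C@@H]1c1cc(OCc2ccccc2)c(OCc2ccccc2)c(OCc2ccccc2)c1)c1cc(OCc2ccccc2)c(OCc2ccccc2)c(OCc2ccccc2)c1 | intermediate
17 | (2R,3R)-5,7-dihydroxy-6-[(2R,3R,4S)-3,5,7-trihydroxy-2-(3,4,5-trihydroxyphenyl)chroman-4-yl]-2-(3,4,5-trihydroxyphenyl)chroman-3-yl 3,4,5-trihydroxybenzoate | O=C(O[C@@H]1Cc2c(cc(O)c([C@H]3c4c(O)cc(O)cc4O[C@H](c4cc(O)c(O)c(O)c4)[C@@H]3O)c2O)O[C@@H]1c1cc(O)c(O)c(O)c1)c1cc(O)c(O)c(O)c1 | target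

**Count**

Total steps: 11. Longest linear sequence: 8 steps (steps 1–6, 10, 11); the lower-unit arm (steps 7–9) joins at step 10.

**Steps most likely to fail**

Step 10 (Proposed new method). The aldehyde may enolise and epimerise at C3 or lose the aryloxy group before it cyclises; the C4 cation may lose the C3 proton instead of being arylated, or be captured by another molecule of product and oligomerise; facial selectivity at C4 may be poor. The fallback uses known chemistry and forms the interflavan bond on a ready-made ring C. It sets out from compound 11. Benzylic oxidation of 11 with DDQ in CH2Cl2 in the presence of 2-ethoxyethanol should give (2R,3R,4S)-5,7-bis(benzyloxy)-4-(2-ethoxyethoxy)-2-[3,4,5-tris(benzyloxy)phenyl]chroman-3-ol F1. Activation of F1 with TMSOTf in CH2Cl2 at −78 °C in the presence of excess 14 should give, by attack of C6 of the C8-capped nucleophile anti to the C3 hydroxyl, (2R,3R)-5,7-bis(benzyloxy)-8-bromo-6-[(2R,3R,4R)-5,7-bis(benzyloxy)-3-hydroxy-2-[3,4,5-tris(benzyloxy)phenyl]chroman-4-yl]-2-[3,4,5-tris(benzyloxy)phenyl]chroman-3-yl 3,4,5-tris(benzyloxy)benzoate F2. Hydrogenolysis of F2 under the conditions of step 11 returns to the route at compound 17.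

Step 4. β-Hydride elimination from the palladium alkoxide of the hindered benzylic alcohol (oxidation to the ketone) and slow C–O reductive elimination may outrun the coupling. The fallback makes the ether at carbon with inversion instead of at oxygen with retention. It sets out from compound 5. Dess–Martin oxidation should give (R)-2-(benzyloxy)-3-[(triisopropylsilyl)oxy]-1-[3,4,5-tris(benzyloxy)phenyl]propan-1-one F3. Chelation-controlled reduction with Zn(BH4)2 in Et2O at −30 °C should give the anti alcohol (1S,2R)-2-(benzyloxy)-3-[(triisopropylsilyl)oxy]-1-[3,4,5-tris(benzyloxy)phenyl]propan-1-ol F4. A Mitsunobu etherification of F4 with 3,5-bis(benzyloxy)phenol (Oc1cc(OCc2ccccc2)cc(OCc2ccccc2)c1), PPh3 and DIAD in toluene at 0 °C should invert the benzylic centre and return to the route at compound 7.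

Step 11. Hydrogenolysis of fourteen benzyl ethers may stall as bromide poisons the catalyst, and the HBr released may cleave the acid-labile interflavan bond of the free polyphenol. The fallback separates the two reductions. It sets out from compound 16. Radical debromination with Bu3SnH and AIBN in toluene at 80 °C should give (2R,3R)-5,7-bis(benzyloxy)-6-[(2R,3R,4R)-3,5,7-tris(benzyloxy)-2-[3,4,5-tris(benzyloxy)phenyl]chroman-4-yl]-2-[3,4,5-tris(benzyloxy)phenyl]chroman-3-yl 3,4,5-tris(benzyloxy)benzoate F5. Hydrogenolysis of F5 (H2, Pd(OH)2/C, THF/MeOH/H2O) then proceeds under neutral conditions and returns to the route at compound 17.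

**Further compounds**

F1 | step 10 | (2R,3R,4S)-5,7-bis(benzyloxy)-4-(2-ethoxyethoxy)-2-[3,4,5-tris(benzyloxy)phenyl]chroman-3-ol | CCOCCO[C@H]1c2c(OCc3ccccc3)cc(OCc3ccccc3)cc2O[C@H](c2cc(OCc3ccccc3)c(OCc3ccccc3)c(OCc3ccccc3)c2)[C@@H]1O
F2 | step 10 | (2R,3R)-5,7-bis(benzyloxy)-8-bromo-6-[(2R,3R,4R)-5,7-bis(benzyloxy)-3-hydroxy-2-[3,4,5-tris(benzyloxy)phenyl]chroman-4-yl]-2-[3,4,5-tris(benzyloxy)phenyl]chroman-3-yl 3,4,5-tris(benzyloxy)benzoate | O=C(O[C@@H]1Cc2c(c(Br)c(OCc5ccccc5)c([C@H]3c4c(OCc5ccccc5)cc(OCc5ccccc5)cc4O[C@H](c4cc(OCc5ccccc5)c(OCc5ccccc5)c(OCc5ccccc5)c4)[C@@H]3O)c2OCc2ccccc2)O[C@@H]1c1cc(OCc2ccccc2)c(OCc2ccccc2)c(OCc2ccccc2)c1)c1cc(OCc2ccccc2)c(OCc2ccccc2)c(OCc2ccccc2)c1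
F3 | step 4 | (R)-2-(benzyloxy)-3-[(triisopropylsilyl)oxy]-1-[3,4,5-tris(benzyloxy)phenyl]propan-1-one | CC(C)[Si](OC[C@@H](OCc1ccccc1)C(=O)c1cc(OCc2ccccc2)c(OCc2ccccc2)c(OCc2ccccc2)c1)(C(C)C)C(C)C
F4 | step 4 | (1S,2R)-2-(benzyloxy)-3-[(triisopropylsilyl)oxy]-1-[3,4,5-tris(benzyloxy)phenyl]propan-1-ol | CC(C)[Si](OC[C@@H](OCc1ccccc1)[C@@H](O)c1cc(OCc2ccccc2)c(OCc2ccccc2)c(OCc2ccccc2)c1)(C(C)C)C(C)C
F5 | step 11 | (2R,3R)-5,7-bis(benzyloxy)-6-[(2R,3R,4R)-3,5,7-tris(benzyloxy)-2-[3,4,5-tris(benzyloxy)phenyl]chroman-4-yl]-2-[3,4,5-tris(benzyloxy)phenyl]chroman-3-yl 3,4,5-tris(benzyloxy)benzoate | O=C(O[C@@H]1Cc2c(cc(OCc5ccccc5)c([C@H]3c4c(OCc5ccccc5)cc(OCc5ccccc5)cc4O[C@H](c4cc(OCc5ccccc5)c(OCc5ccccc5)c(OCc5ccccc5)c4)[C@@H]3OCc3ccccc3)c2OCc2ccccc2)O[C@@H]1c1cc(OCc2ccccc2)c(OCc2ccccc2)c(OCc2ccccc2)c1)c1cc(OCc2ccccc2)c(OCc2ccccc2)c(OCc2ccccc2)c1
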